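## Plan

Ring atoms are numbered as in p-menthane: C1 carries CH3, C2 is the vinylic CH, C4 carries O and isopropyl.

1. Retrosynthesis: the hindered ester C–O bond is cut last (tertiary alkoxide plus aroyl chloride). In the (R)-terpinen-4-ol ring the bonds C2–C3 and C4–C5 are cut together, a [4+2] disconnection.
2. Enabling feature: a six-membered carbocycle whose oxygenated quaternary C4 is 1,4 to the CH3-bearing sp2 carbon C1 and is flanked by CH2 groups. With C1 as a carbonyl this is the retron of a Diels–Alder reaction of a 1-amino-3-siloxybutadiene (gives C2, C1, C6, C5) with 2-isopropylacrolein (gives C3, C4). The formyl group is a helper that is later exchanged for oxygen.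
3. Forward: ring first (4-formyl-4-isopropylcyclohexenone), then CHO to OH (Baeyer–Villiger), C1=O to C1(CH3)=C2 through the α′-enol triflate, and C5=C6 saturated with diimide. The aryl acid is made by double Stille prenylation and joined last.
4. Stereochemistry: C4, the only stereocentre, is set in the Diels–Alder step by a chiral diol (hydrogen-bond) catalyst and survives the carbon-to-oxygen migration with retention. It keeps its meaning because the enone C5=C6 marks one ring arm while the new double bond is placed regiospecifically on the other; no symmetric ring intermediate is passed.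

Key step: step 2

Assumption: the (R,R)-diol catalyst is taken to leave open the enal face that leads to the (R)-aldehyde; if the sense proved opposite, the (S,S)-catalyst would be used, and the same holds for the chiral auxiliary and chiral base in the fallbacks.

## Route

Step 1
Reactants: 1 3-methylbutanal
Product: 2 3-methyl-2-methylidenebutanal (2-isopropylacrolein)
Conditions: 37% aq. CH2O, pyrrolidine (10 mol%), EtCO2H (10 mol%), iPrOH, 45 °C
Reagents that add atoms: formaldehyde C=O
Why: Mannich-type α-methylenation, in which the enamine of 1 adds to the iminium ion of formaldehyde and the β-amino aldehyde loses the amine to give the 2-substituted acrolein; no stereocentre is formed.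

Step 2
Reactants: 2 3-methyl-2-methylidenebutanal; 3 (E)-3-[(tert-butyldimethylsilyl)oxy]-N,N-dimethylbuta-1,3-dien-1-amine
Product: 5 (R)-1-isopropyl-4-oxocyclohex-2-ene-1-carbaldehyde, via endo amino silyl enol ether cycloadduct 4 (not isolated)
Conditions: (R,R)-1-naphthyl-TADDOL [(4R,5R)-2,2-dimethyl-α,α,α′,α′-tetra(1-naphthyl)-1,3-dioxolane-4,5-dimethanol] (20 mol%), toluene, −78 °C; then AcCl, Et2O, −78 °C → rt
Reagents that add atoms: none
Why: Asynchronous concerted normal-demand Diels–Alder reaction in which a hydroxyl group of the diol hydrogen-bonds to the formyl oxygen of 2 and lowers its LUMO; the ring is closed in a single suprafacial [4π+2π] event (endo transition state) that forms C2–C3 and C4–C5 together. The closest known reaction type is the hydrogen-bond-catalysed enantioselective Diels–Alder reaction of 1-amino-3-siloxybutadienes with α-substituted acroleins to give 4-alkyl-4-formylcyclohex-2-enones. Regioselectivity is required and is secured by the diene itself: the 1-amino and 3-siloxy donors both make the CH2 terminus the nucleophilic end, so it bonds to the β-CH2 of the enal (C2–C3) while the aminated terminus bonds to the α-carbon (C4–C5). The quaternary C4 is the only lasting stereocentre and is controlled by the catalyst, whose naphthyl groups should shield one face of the s-trans enal held in place by its α-isopropyl group; the aminated carbon of 4 is also stereogenic (endo rule, E-diene) but is erased at once. Acetyl chloride then acylates the amine, which leaves together with the silyl group to give the enone. The enone C5=C6 marks the ring arm that must end saturated and leaves C2 (α′) free for the final double bond.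

Step 3
Reactants: 5 (R)-1-isopropyl-4-oxocyclohex-2-ene-1-carbaldehyde
Product: 7 (R)-4-hydroxy-4-isopropylcyclohex-2-en-1-one, via formate ester 6 (not isolated)
Conditions: 3-chloroperbenzoic acid (mCPBA), CH2Cl2, 0 °C → rt; then KHCO3 (cat.), MeOH, 0 °C
Reagents that add atoms: 3-chloroperbenzoic acid OOC(=O)c1cccc(Cl)c1
Why: Baeyer–Villiger oxidation of an aldehyde with a quaternary α-carbon, in which the tertiary allylic C4 should migrate to oxygen in preference to hydride and with retention, so the configuration from step 2 becomes that of the carbinol carbon; the electron-poor enone C=C resists the electrophilic peracid, and mild methanolysis cleaves the formate.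

Step 4
Reactants: 7 (R)-4-hydroxy-4-isopropylcyclohex-2-en-1-one
Product: 8 (R)-4-isopropyl-4-[(triethylsilyl)oxy]cyclohex-2-en-1-one
Conditions: Et3SiOTf, 2,6-lutidine, CH2Cl2, −78 → 0 °C
Reagents that add atoms: triethylsilyl trifluoromethanesulfonate CC[Si](CC)(CC)OS(=O)(=O)C(F)(F)F
Why: Silylation of a hindered tertiary alcohol with a silyl triflate and a non-nucleophilic base; the silyl ether masks the alkoxide in the enolate and Grignard steps and keeps the later cyclohexadiene from ionising at C4.

Step 5
Reactants: 8 (R)-4-isopropyl-4-[(triethylsilyl)oxy]cyclohex-2-en-1-one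
Product: 9 (R)-4-isopropyl-4-[(triethylsilyl)oxy]cyclohexa-1,5-dien-1-yl trifluoromethanesulfonate
Conditions: LiN(iPr)2, THF, −78 °C; then PhNTf2, −78 → 0 °C
Reagents that add atoms: N-phenylbis(trifluoromethanesulfonimide) O=S(=O)(N(c1ccccc1)S(=O)(=O)C(F)(F)F)C(F)(F)F
Why: Kinetic deprotonation of a cyclohex-2-enone by a lithium amide removes the α′-proton at C2 (the γ-position C4 has no hydrogen), and O-sulfonylation of the cross-conjugated enolate fixes the future double bond between C1 and C2, on the arm that does not carry the enone C=C.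

Step 6
Reactants: 9 (R)-4-isopropyl-4-[(triethylsilyl)oxy]cyclohexa-1,5-dien-1-yl trifluoromethanesulfonate
Product: 10 (R)-triethyl[(1-isopropyl-4-methylcyclohexa-2,4-dien-1-yl)oxy]silane
Conditions: MeMgBr, Fe(acac)3 (5 mol%), THF/NMP, −30 °C
Reagents that add atoms: methylmagnesium bromide C[Mg]Br
Why: Iron-catalysed Kumada-type cross-coupling of an alkenyl triflate with a methyl Grignard reagent should replace OTf by CH3 at C1 without moving the double bonds; the silyl ether is inert.

Step 7
Reactants: 10 (R)-triethyl[(1-isopropyl-4-methylcyclohexa-2,4-dien-1-yl)oxy]silane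
Product: 11 (R)-triethyl[(1-isopropyl-4-methylcyclohex-3-en-1-yl)oxy]silane
Conditions: 2-nitrobenzenesulfonylhydrazide, Et3N, CH2Cl2, 23 °C
Reagents that add atoms: none
Why: Diimide reduction, a concerted syn transfer of two hydrogens that should go to the cis-disubstituted C5=C6 bond of the conjugated diene much faster than to the trisubstituted C1=C2 bond; diimide adds only 1,2 and cannot shift double bonds, so the alkene stays on the C2 side and the C4 configuration keeps its meaning.

Step 8
Reactants: 11 (R)-triethyl[(1-isopropyl-4-methylcyclohex-3-en-1-yl)oxy]silane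
Product: 12 (R)-1-isopropyl-4-methylcyclohex-3-en-1-ol [(R)-terpinen-4-ol]
Conditions: Bu4NF, THF, 0 °C → rt
Reagents that add atoms: none
Why: Fluoride-induced Si–O cleavage frees the tertiary alcohol without acid, which avoids acid-catalysed double-bond migration between the two ring arms (that would racemise the compound) and dehydration.

Step 9
Reactants: 13 3,5-dibromo-4-hydroxybenzoic acid
Product: 14 methyl 3,5-dibromo-4-methoxybenzoate
Conditions: MeI, K2CO3, DMF, 40 °C
Reagents that add atoms: iodomethane CI
Why: Williamson-type double O-methylation (SN2 on iodomethane) of the carboxylate and of the phenoxide, which is made more acidic by the two ortho bromines.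

Step 10
Reactants: 14 methyl 3,5-dibromo-4-methoxybenzoate; 15 tributyl(3-methylbut-2-en-1-yl)stannane
Product: 16 methyl 4-methoxy-3,5-bis(3-methylbut-2-en-1-yl)benzoate
Conditions: Pd(PPh3)4 (10 mol%), DMF, 100 °C
Reagents that add atoms: none
Why: Twofold Stille coupling: each aryl bromide adds oxidatively to zerovalent palladium, the prenyl group is transferred from tin, and reductive elimination at the unsubstituted allyl terminus should give the linear 3-methylbut-2-enyl arene; ester and ether are untouched.

Step 11
Reactants: 16 methyl 4-methoxy-3,5-bis(3-methylbut-2-en-1-yl)benzoate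
Product: 17 4-methoxy-3,5-bis(3-methylbut-2-en-1-yl)benzoic acid
Conditions: LiOH, THF/MeOH/H2O, 50 °C; then 1 M HCl, 0 °C
Reagents that add atoms: lithium hydroxide [Li+].[OH-]
Why: Saponification by acyl–oxygen cleavage of an unhindered methyl benzoate; the trisubstituted alkenes are stable to base, and acidification is done cold with dilute acid.

Step 12
Reactants: 17 4-methoxy-3,5-bis(3-methylbut-2-en-1-yl)benzoic acid; 12 (R)-1-isopropyl-4-methylcyclohex-3-en-1-ol
Product: 19 (R)-1-isopropyl-4-methylcyclohex-3-en-1-yl 4-methoxy-3,5-bis(3-methylbut-2-en-1-yl)benzoate, via acid chloride 18 (not isolated)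
Conditions: 17, 1-chloro-N,N,2-trimethylprop-1-en-1-amine, CH2Cl2, 0 °C → rt; 12, n-BuLi, THF, −78 °C; then the two solutions combined, −78 °C → rt
Reagents that add atoms: none
Why: Acylation of a preformed lithium tertiary alkoxide by an acid chloride made under neutral conditions (no HCl to add to the prenyl groups) overcomes the low nucleophilicity of the hindered alcohol; no bond to C4 is broken, so the configuration is retained.

## Compound list

1 | 3-methylbutanal | CC(C)CC=O | starting material
2 | 3-methyl-2-methylidenebutanal (2-isopropylacrolein) | C=C(C=O)C(C)C | intermediate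
3 | (E)-3-[(tert-butyldimethylsilyl)oxy]-N,N-dimethylbuta-1,3-dien-1-amine | CN(C)/C=C/C(=C)O[Si](C)(C)C(C)(C)C | starting material
4 | (1R,2R)-4-[(tert-butyldimethylsilyl)oxy]-2-(dimethylamino)-1-isopropylcyclohex-3-ene-1-carbaldehyde (endo cycloadduct) | O=C[C@@]1(C(C)C)CCC(O[Si](C)(C)C(C)(C)C)=C[C@H]1N(C)C | intermediate
5 | (R)-1-isopropyl-4-oxocyclohex-2-ene-1-carbaldehyde | O=C[C@@]1(C(C)C)CCC(=O)C=C1 | intermediate
6 | (R)-1-isopropyl-4-oxocyclohex-2-en-1-yl formate | O=CO[C@@]1(C(C)C)CCC(=O)C=C1 | intermediate
7 | (R)-4-hydroxy-4-isopropylcyclohex-2-en-1-one | O[C@@]1(C(C)C)CCC(=O)C=C1 | intermediate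
8 | (R)-4-isopropyl-4-[(triethylsilyl)oxy]cyclohex-2-en-1-one | CC[Si](CC)(CC)O[C@@]1(C(C)C)CCC(=O)C=C1 | intermediate
9 | (R)-4-isopropyl-4-[(triethylsilyl)oxy]cyclohexa-1,5-dien-1-yl trifluoromethanesulfonate | CC[Si](CC)(CC)O[C@@]1(C(C)C)CC=C(OS(=O)(=O)C(F)(F)F)C=C1 | intermediate
10 | (R)-triethyl[(1-isopropyl-4-methylcyclohexa-2,4-dien-1-yl)oxy]silane | CC[Si](CC)(CC)O[C@@]1(C(C)C)CC=C(C)C=C1 | intermediate
11 | (R)-triethyl[(1-isopropyl-4-methylcyclohex-3-en-1-yl)oxy]silane | CC[Si](CC)(CC)O[C@@]1(C(C)C)CC=C(C)CC1 | intermediate
12 | (R)-1-isopropyl-4-methylcyclohex-3-en-1-ol [(R)-terpinen-4-ol] | O[C@@]1(C(C)C)CC=C(C)CC1 | intermediate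
13 | 3,5-dibromo-4-hydroxybenzoic acid | OC(=O)c1cc(Br)c(O)c(Br)c1 | starting material
14 | methyl 3,5-dibromo-4-methoxybenzoate | COC(=O)c1cc(Br)c(OC)c(Br)c1 | intermediate
15 | tributyl(3-methylbut-2-en-1-yl)stannane | CCCC[Sn](CCCC)(CCCC)CC=C(C)C | starting material
16 | methyl 4-methoxy-3,5-bis(3-methylbut-2-en-1-yl)benzoate | COC(=O)c1cc(CC=C(C)C)c(OC)c(CC=C(C)C)c1 | intermediate
17 | 4-methoxy-3,5-bis(3-methylbut-2-en-1-yl)benzoic acid | OC(=O)c1cc(CC=C(C)C)c(OC)c(CC=C(C)C)c1 | intermediate
18 | 4-methoxy-3,5-bis(3-methylbut-2-en-1-yl)benzoyl chloride | ClC(=O)c1cc(CC=C(C)C)c(OC)c(CC=C(C)C)c1 | intermediate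
19 | (R)-1-isopropyl-4-methylcyclohex-3-en-1-yl 4-methoxy-3,5-bis(3-methylbut-2-en-1-yl)benzoate | COc1c(CC=C(C)C)cc(C(=O)O[C@@]2(C(C)C)CC=C(C)CC2)cc1CC=C(C)C | target

## Step count and risks

Total step count: 12. Longest linear sequence: 9 steps (steps 1 to 8, then step 12).

Steps most likely to fail:

**Step 2.** Facial discrimination of the hindered α-isopropyl enal by a single hydrogen bond may be insufficient, and the uncatalysed background cycloaddition may compete, which would erode the enantiomeric purity of all later compounds. The fallback moves stereocontrol from the catalyst to an auxiliary bound to the diene. It sets out from compound 2. 4-Methoxybut-3-en-2-one is condensed with (2R,5R)-2,5-diphenylpyrrolidine to give the vinylogous amide (E)-4-[(2R,5R)-2,5-diphenylpyrrolidin-1-yl]but-3-en-2-one F1. Enolisation with KN(SiMe3)2 and silylation with tert-butyldimethylsilyl chloride give the chiral diene (2R,5R)-1-[(E)-3-((tert-butyldimethylsilyl)oxy)buta-1,3-dien-1-yl]-2,5-diphenylpyrrolidine F2. Uncatalysed Diels–Alder reaction of F2 with 2 (toluene, −20 °C) should give the cycloadduct (1R,2R)-4-((tert-butyldimethylsilyl)oxy)-2-[(2R,5R)-2,5-diphenylpyrrolidin-1-yl]-1-isopropylcyclohex-3-ene-1-carbaldehyde F3. Aqueous HF in MeCN then releases the auxiliary and the silyl group, and the fallback returns to the route at compound 5.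

**Step 7.** The trisubstituted double bond may be over-reduced, or silanol may be lost from C4 with aromatisation while the acid-labile diene is handled. The fallback sets out from compound 8 and re-creates the asymmetry by desymmetrisation. Hydrogenation of the enone C=C (H2, Pd/C, EtOAc) gives the achiral ketone 4-isopropyl-4-((triethylsilyl)oxy)cyclohexan-1-one F4. Enantioselective deprotonation with lithium (R,R)-bis(1-phenylethyl)amide and LiCl in THF at −100 °C, with trapping by PhNTf2, should give (R)-4-isopropyl-4-((triethylsilyl)oxy)cyclohex-1-en-1-yl trifluoromethanesulfonate F5. Methylation with MeMgBr and Fe(acac)3 as in step 6 returns to the route at compound 11.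

**Step 3.** Hydride may migrate instead of the quaternary carbon in the peracid adduct (over-oxidation to the acid, then decarboxylation), or the formyl group may be lost by retro-Claisen-type cleavage. The fallback sets out from compound 5 and lets an acetyl group, which has no hydride to migrate, carry the oxidation. Aldehyde-selective addition of MeTi(OiPr)3 gives (4R)-4-(1-hydroxyethyl)-4-isopropylcyclohex-2-en-1-one F6. Dess–Martin oxidation gives (R)-4-acetyl-4-isopropylcyclohex-2-en-1-one F7. Baeyer–Villiger oxidation with mCPBA, in which the tertiary carbon migrates in preference to methyl and with retention, gives (R)-1-isopropyl-4-oxocyclohex-2-en-1-yl acetate F8. Methanolysis (K2CO3, MeOH) returns to the route at compound 7.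

Further compounds
F1 | step 2 | (E)-4-[(2R,5R)-2,5-diphenylpyrrolidin-1-yl]but-3-en-2-one | CC(=O)/C=C/N1[C@@H](c2ccccc2)CC[C@@H]1c1ccccc1
F2 | step 2 | (2R,5R)-1-[(E)-3-((tert-butyldimethylsilyl)oxy)buta-1,3-dien-1-yl]-2,5-diphenylpyrrolidine | C=C(O[Si](C)(C)C(C)(C)C)/C=C/N1[C@@H](c2ccccc2)CC[C@@H]1c1ccccc1
F3 | step 2 | (1R,2R)-4-((tert-butyldimethylsilyl)oxy)-2-[(2R,5R)-2,5-diphenylpyrrolidin-1-yl]-1-isopropylcyclohex-3-ene-1-carbaldehyde | O=C[C@@]1(C(C)C)CCC(O[Si](C)(C)C(C)(C)C)=C[C@H]1N1[C@@H](c2ccccc2)CC[C@@H]1c1ccccc1
F4 | step 7 | 4-isopropyl-4-((triethylsilyl)oxy)cyclohexan-1-one | CC[Si](CC)(CC)OC1(C(C)C)CCC(=O)CC1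
F5 | step 7 | (R)-4-isopropyl-4-((triethylsilyl)oxy)cyclohex-1-en-1-yl trifluoromethanesulfonate | CC[Si](CC)(CC)O[C@@]1(C(C)C)CC=C(OS(=O)(=O)C(F)(F)F)CC1
F6 | step 3 | (4R)-4-(1-hydroxyethyl)-4-isopropylcyclohex-2-en-1-one | CC(O)[C@@]1(C(C)C)CCC(=O)C=C1
F7 | step 3 | (R)-4-acetyl-4-isopropylcyclohex-2-en-1-one | CC(=O)[C@@]1(C(C)C)CCC(=O)C=C1
F8 | step 3 | (R)-1-isopropyl-4-oxocyclohex-2-en-1-yl acetate | CC(=O)O[C@@]1(C(C)C)CCC(=O)C=C1
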